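Leave the stop at 2.0 h and spend the next hour on the charge series, not on a longer run. Count half-lives to see why.

| flask | starting material | partner | capture agent | remark | time |
|---|---|---|---|---|---|
| north-west | 0.080 M | 0.26 M | 0.25 M | run made earlier |  |
| gamma | 0.080 M | 0.175 M | 0.250 M |  | 2.0 h |
| theta | 0.12 M | 0.175 M | 0.250 M |  | 2.0 h |
| alpha | 0.15 M | 0.175 M | 0.250 M |  | 2.0 h |
| beta | 0.25 M | 0.175 M | 0.250 M |  | 2.0 h |

north-west run (percent of the starting material charged)

| time / min | target / % | homo product / % |
|---|---|---|
| 12.0 | 3.8 | 0.3 |
| 25.0 | 8.7 | 1.2 |
| 40.0 | 9.9 | 0.8 |
| 50.0 | 14.3 | 0 |
| 60.0 | 16.5 | 0.9 |
| 80.0 | 15.2 | 0.9 |

(standard deviation of a reading: 1 percentage point)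

- in percentages every species weighs as the starting material in it: one homo product counts as two
- "hardly changes" means that all values lie within two and a half points (for a concentration: within two and a half percent of the largest)

- share of target in all that became target or homo product or trapped intermediate or side product for gamma, theta, alpha, beta, in this order
- the course of these numbers from the first flask to the last (rises, then falls / falls all the way / rises all the way / hardly changes / falls, then rises)

In the north-west run, the last two target readings average 15.8%, and target reads 8.7% at 25.0 min, about half of that level. So take the run half-life, the time in which target reaches half of that level, as 25.0 min. This is a reading and carries the scatter of 1 percentage point.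

Then 2.0 h holds 4.80 run half-lives, and that count estimates 3.59% of the starting material unused. If the rate-limiting step is first order in starting material, the count carries over to each c(starting material) in the series, so expect little gain from waiting longer.

Homo product reads 0.9% at 80.0 min, within the scatter of nothing. Expect the course to hardly change as the charge rises, and don't stretch the time.

The forecast gives 14.5%, 14.5%, 14.5% and 15%, with a course that hardly changes. It notes that “Raising starting material adds a little homo”.

The flasks give 29.1%, 28.8%, 28.6% and 27.8%, and the course hardly changes.

    open intermediate + capture agent → trapped intermediate (k = 0.00220 /M/s)
    open intermediate → decomposed reagent (k = 0.00400 /s)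
    open intermediate → side product (k = 0.00140 /s)
    starting material → open intermediate (k = 6.80 × 10⁻⁴ /s)
    2 open intermediate → homo product (k = 0.00130 /M/s)
    partner + open intermediate → target (k = 0.00470 /M/s)

Keep the stop: starting material stands at 0.75% in gamma and 0.75% in beta at 2.00 h, and reading beta at 20.0 h instead makes no difference to its share. By the step to decomposed reagent alone, the half-life of open intermediate in gamma is 2.9 min, far shorter than the run half-life of 25.0 min, and 58.7% of gamma's starting material ends there, outside the share. Take that step away and the course no longer stays flat: gamma's share goes from 29.1% to 28.2%, and beta's from 27.8% to 25.3%.

The data are calculated for an exercise, noise included.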